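**Remark:** carotenoid numbering is used (C1–C6 = ring of the triol half, primed locants = furanoid half). The target is read from the SMILES as the all-E (3S,5R,6R,3′S,5′R,8′R) isomer. Compounds 1, 2, 9 and 25 are taken as catalogue materials.

## Strategy

The cyclohexane ring of the triol half (ring A, C1–C6) is cut into a C1–C6–C5 unit, an enolised 1,2-diketone, and a C2–C3–C4 methallyl unit whose methyl masks the C3 oxygen. The key step exploits the flanking of C6 by the gem-dimethyl carbon C1 and the methyl carbinol C5: a copper-bis(oxazoline)-catalysed Claisen rearrangement/carbonyl-ene domino converts acyclic enol ether 3 into cyclohexanone 5, the sigmatropic shift forming C1–C2 and the ene closure C4–C5, enantioselectively. Ketone 8 derived from 5 serves both halves (same C3/C5 configuration): chelation-controlled alkynylation leads to the triol end; anti alkynylation, anti-SN2′ reduction and allenol cycloisomerisation to the furanoid end. Two Wittig couplings with a C10 dialdehyde finish.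

Key step: step 2

(R,R)-tBu-box = 2,2′-(propane-2,2-diyl)bis[(4R)-4-tert-butyl-4,5-dihydro-1,3-oxazole].

## Route

**Step 1**
Reactants: 1 4-methylpentane-2,3-dione; 2 3-bromo-2-methylprop-1-ene
Product: 3 4-methyl-3-[(2-methylprop-2-en-1-yl)oxy]pent-3-en-2-one
Conditions: K2CO3, DMF, 40 °C
Reagents that add atoms: none
Why: Williamson-type O-alkylation of the more substituted, thermodynamically preferred enolate of the 1,2-dione (diosphenol ether formation); any C-allylated material is compound 4 itself and converges in step 2, and the regioisomeric enol ether is removed by distillation.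

**Step 2**
Reactants: 3 4-methyl-3-[(2-methylprop-2-en-1-yl)oxy]pent-3-en-2-one
Product: 5 (2R)-2-hydroxy-2,6,6-trimethyl-4-methylidenecyclohexan-1-one, via allyl diketone 4 (not isolated)
Conditions: [Cu((R,R)-tBu-box)](SbF6)2 (10 mol %), 4 Å MS, CH2Cl2, 25 → 40 °C
Reagents that add atoms: none
Why: Proposed new method: two-point binding of 3 (ether oxygen and acetyl oxygen) to the divalent copper Lewis acid should accelerate the [3,3] Claisen shift that joins C1 to C2 and unveils diketone 4, which stays chelated through both carbonyls so that the methallyl alkene adds to the activated acetyl carbonyl in a carbonyl-ene reaction with hydrogen transfer from the allylic methyl, joining C4 to C5. The closest known reaction types are the copper-bis(oxazoline)-catalysed Claisen rearrangement of 2-alkoxycarbonyl allyl vinyl ethers and its domino extension with an intramolecular carbonyl-ene step, the thermal Claisen rearrangement of diosphenol allyl ethers, and the copper-bis(oxazoline)-catalysed ene cyclisation of unsaturated 2-oxo esters; new is the 2-acyl (1,2-dione) substrate class. The six-membered ring closes in the type 2 intramolecular ene mode (6-exo-trig at the C5 carbonyl, the ene alkene ending as the exocyclic methylene at C3). The only new stereocentre, C5, is controlled by the tert-butyl groups of the C2-symmetric ligand shielding one face of the chelated acetyl carbonyl; by analogy with additions to chelated pyruvates the (R,R) ligand should expose the re face and give (R), and the mirror-image ligand is equally available should the sense prove opposite. The step needs ene attack at the acetyl and not at the C6 carbonyl, and an exocyclic and not an endocyclic alkene; the first is secured because closure at C6 would be a strained five-membered type 2 ene onto a carbonyl flanked by quaternary C1, the second by the concerted hydrogen transfer from the methyl group.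

**Step 3**
Reactants: 5 (2R)-2-hydroxy-2,6,6-trimethyl-4-methylidenecyclohexan-1-one
Product: 6 (2R)-2-hydroxy-2,6,6-trimethylcyclohexane-1,4-dione
Conditions: O3, CH2Cl2/MeOH, −78 °C; then Me2S
Reagents that add atoms: ozone, [O-][O+]=O
Why: Ozonolysis of the only alkene gives the C3 ketone, and the neutral reductive work-up should avoid dehydration or retro-aldol cleavage of the β-hydroxy ketone.

**Step 4**
Reactants: 6 (2R)-2-hydroxy-2,6,6-trimethylcyclohexane-1,4-dione
Product: 7 (2R,4S)-2,4-dihydroxy-2,6,6-trimethylcyclohexan-1-one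
Conditions: Me4NBH(OAc)3, MeCN/AcOH 1:1, −30 °C
Reagents that add atoms: none
Why: Evans–Saksena reduction: the C5 hydroxyl binds boron and delivers hydride to the unhindered C3 ketone from its own face, so C3 (S) is set 1,3-anti (trans) to C5–OH, while the C6 ketone between two quaternary carbons should stay untouched.

**Step 5**
Reactants: 7 (2R,4S)-2,4-dihydroxy-2,6,6-trimethylcyclohexan-1-one
Product: 8 (2R,4S)-4-[(tert-butyldimethylsilyl)oxy]-2-hydroxy-2,6,6-trimethylcyclohexan-1-one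
Conditions: TBSCl, imidazole, DMF, 0 °C → rt
Reagents that add atoms: tert-butyldimethylsilyl chloride, CC(C)(C)[Si](C)(C)Cl
Why: Silylation of the secondary C3 hydroxyl, selective because the C5 hydroxyl is tertiary and hindered.

**Step 6**
Reactants: 8 (2R,4S)-4-[(tert-butyldimethylsilyl)oxy]-2-hydroxy-2,6,6-trimethylcyclohexan-1-one; 9 (2E)-3-methylpent-2-en-4-yn-1-ol
Product: 11 (1S,2R,4S)-4-[(tert-butyldimethylsilyl)oxy]-1-[(3E)-5-hydroxy-3-methylpent-3-en-1-yn-1-yl]-2,6,6-trimethylcyclohexane-1,2-diol, via dimagnesium acetylide 10 (not isolated)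
Conditions: 9 (3 equiv), EtMgBr (6.5 equiv), THF, 0 → 40 °C; then 8, THF/toluene, 0 °C → rt; pH 7 aqueous work-up
Reagents that add atoms: none
Why: Chelation-controlled (Cram chelate) Grignard addition: the magnesium alkoxide at C5 binds the C6 carbonyl, which places C5–O in the carbonyl plane and the C5 methyl axial, so the acetylide should enter anti to that methyl, i.e. syn to C5–O, setting C6 with the 5,6-trans-diol relationship.

**Step 7**
Reactants: 11 (1S,2R,4S)-4-[(tert-butyldimethylsilyl)oxy]-1-[(3E)-5-hydroxy-3-methylpent-3-en-1-yn-1-yl]-2,6,6-trimethylcyclohexane-1,2-diol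
Product: 12 (1R,2R,4S)-4-[(tert-butyldimethylsilyl)oxy]-1-[(1E,3E)-5-hydroxy-3-methylpenta-1,3-dien-1-yl]-2,6,6-trimethylcyclohexane-1,2-diol
Conditions: NaAlH2(OCH2CH2OMe)2 (Red-Al), THF, 0 °C → rt; Rochelle salt work-up
Reagents that add atoms: none
Why: Alkoxide-directed trans-hydroalumination of the propargylic alcohol should give the (7E) alkene only; C6 is unchanged (its descriptor changes from S to R only through the priority rules).

**Step 8**
Reactants: 12 (1R,2R,4S)-4-[(tert-butyldimethylsilyl)oxy]-1-[(1E,3E)-5-hydroxy-3-methylpenta-1,3-dien-1-yl]-2,6,6-trimethylcyclohexane-1,2-diol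
Product: 14 {(2E,4E)-5-[(1R,2R,4S)-4-[(tert-butyldimethylsilyl)oxy]-1,2-dihydroxy-2,6,6-trimethylcyclohexyl]-3-methylpenta-2,4-dien-1-yl}triphenylphosphonium bromide, via allylic bromide 13 (not isolated)
Conditions: CBr4 (1.1 equiv), PPh3 (2.5 equiv), 2,6-lutidine (cat.), CH2Cl2, −30 °C → rt
Reagents that add atoms: tetrabromomethane, BrC(Br)(Br)Br; triphenylphosphine, c1ccc(cc1)P(c1ccccc1)c1ccccc1
Why: Appel bromination of the primary allylic alcohol under non-acidic conditions (tertiary alcohols do not react at low temperature), with the labile bromide quaternised in situ by the excess phosphine.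

**Step 9**
Reactants: 9 (2E)-3-methylpent-2-en-4-yn-1-ol
Product: 15 tert-butyldimethyl{[(2E)-3-methylpent-2-en-4-yn-1-yl]oxy}silane
Conditions: TBSCl, imidazole, CH2Cl2, 0 °C → rt
Reagents that add atoms: tert-butyldimethylsilyl chloride, CC(C)(C)[Si](C)(C)Cl
Why: Standard silylation of a primary alcohol, needed so that the later palladium step meets no allylic leaving group.

**Step 10**
Reactants: 8 (2R,4S)-4-[(tert-butyldimethylsilyl)oxy]-2-hydroxy-2,6,6-trimethylcyclohexan-1-one
Product: 16 tert-butyl [(1R,5S)-5-[(tert-butyldimethylsilyl)oxy]-1,3,3-trimethyl-2-oxocyclohexyl] carbonate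
Conditions: Boc2O, DMAP (0.2 equiv), MeCN, rt → 40 °C
Reagents that add atoms: di-tert-butyl dicarbonate, CC(C)(C)OC(=O)OC(=O)OC(C)(C)C
Why: DMAP-catalysed acylation of the tertiary α-hydroxy ketone (no enolisable positions) removes the chelating hydroxyl and installs the carbon of the later cyclic carbonate.

**Step 11**
Reactants: 16 tert-butyl [(1R,5S)-5-[(tert-butyldimethylsilyl)oxy]-1,3,3-trimethyl-2-oxocyclohexyl] carbonate; 15 tert-butyldimethyl{[(2E)-3-methylpent-2-en-4-yn-1-yl]oxy}silane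
Product: 19 (3aR,5S,7aR)-5-[(tert-butyldimethylsilyl)oxy]-7a-[(3E)-5-[(tert-butyldimethylsilyl)oxy]-3-methylpent-3-en-1-yn-1-yl]-3a,7,7-trimethylhexahydro-2H-1,3-benzodioxol-2-one, via lithium acetylide 17 (not isolated), via lithium alkoxide 18 (not isolated)
Conditions: 15, n-BuLi, THF, −78 °C; then 16, −78 → 0 °C; H2O quench
Reagents that add atoms: none
Why: Felkin–Anh (polar) addition: without a chelating hydroxyl the acetylide should attack axially, anti to the axial C5 acyloxy group and the axial C1 methyl, so C6–O ends cis to C5–O, and this alkoxide then transfers onto the neighbouring carbonate (5-exo-trig, loss of tert-butoxide) to close the cis-fused cyclic carbonate.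

**Step 12**
Reactants: 19 (3aR,5S,7aR)-5-[(tert-butyldimethylsilyl)oxy]-7a-[(3E)-5-[(tert-butyldimethylsilyl)oxy]-3-methylpent-3-en-1-yn-1-yl]-3a,7,7-trimethylhexahydro-2H-1,3-benzodioxol-2-one
Product: 20 (1R,5S)-5-[(tert-butyldimethylsilyl)oxy]-2-[(aS,3E)-5-[(tert-butyldimethylsilyl)oxy]-3-methylpenta-1,3-dien-1-ylidene]-1,3,3-trimethylcyclohexan-1-ol
Conditions: Pd2(dba)3·CHCl3 (2.5 mol %), PBu3 (10 mol %), HCO2NH4 (3 equiv), THF, rt
Reagents that add atoms: none
Why: Formate hydrogenolysis of a propargylic carbonate: zerovalent palladium ionises the C6–O bond anti (SN2′) with loss of CO2, formate supplies the hydride and reductive elimination places H on C8 anti to the departed oxygen, so the allene axis should form as (6S) while C5 keeps its oxygen as the free hydroxyl.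

**Step 13**
Reactants: 20 (1R,5S)-5-[(tert-butyldimethylsilyl)oxy]-2-[(aS,3E)-5-[(tert-butyldimethylsilyl)oxy]-3-methylpenta-1,3-dien-1-ylidene]-1,3,3-trimethylcyclohexan-1-ol
Product: 21 tert-butyl{[(2E)-3-[(2R,6S,7aR)-6-[(tert-butyldimethylsilyl)oxy]-4,4,7a-trimethyl-2,4,5,6,7,7a-hexahydro-1-benzofuran-2-yl]but-2-en-1-yl]oxy}dimethylsilane
Conditions: AgNO3 (0.2 equiv), CaCO3, acetone/H2O 4:1, rt, dark
Reagents that add atoms: none
Why: Silver-catalysed 5-endo-trig cycloisomerisation of the α-hydroxyallene: the C5 hydroxyl adds to C8 in the plane of the C6 substituents, so the axial chirality is transferred to the centre and the C9 chain should end on the dihydrofuran face that carries C4, i.e. (8R).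

**Step 14**
Reactants: 21 tert-butyl{[(2E)-3-[(2R,6S,7aR)-6-[(tert-butyldimethylsilyl)oxy]-4,4,7a-trimethyl-2,4,5,6,7,7a-hexahydro-1-benzofuran-2-yl]but-2-en-1-yl]oxy}dimethylsilane
Product: 22 (2E)-3-[(2R,6S,7aR)-6-[(tert-butyldimethylsilyl)oxy]-4,4,7a-trimethyl-2,4,5,6,7,7a-hexahydro-1-benzofuran-2-yl]but-2-en-1-ol
Conditions: HF·pyridine, excess pyridine, THF, 0 °C
Reagents that add atoms: none
Why: Buffered fluoride should cleave the primary allylic silyl ether well before the hindered secondary one, and the near-neutral medium protects the doubly allylic C8 ether from ionisation.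

**Step 15**
Reactants: 22 (2E)-3-[(2R,6S,7aR)-6-[(tert-butyldimethylsilyl)oxy]-4,4,7a-trimethyl-2,4,5,6,7,7a-hexahydro-1-benzofuran-2-yl]but-2-en-1-ol
Product: 24 {(2E)-3-[(2R,6S,7aR)-6-[(tert-butyldimethylsilyl)oxy]-4,4,7a-trimethyl-2,4,5,6,7,7a-hexahydro-1-benzofuran-2-yl]but-2-en-1-yl}triphenylphosphonium bromide, via allylic bromide 23 (not isolated)
Conditions: CBr4 (1.1 equiv), PPh3 (2.5 equiv), 2,6-lutidine (cat.), CH2Cl2, −30 °C → rt
Reagents that add atoms: tetrabromomethane, BrC(Br)(Br)Br; triphenylphosphine, c1ccc(cc1)P(c1ccccc1)c1ccccc1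
Why: Appel bromination and in situ quaternisation under non-acidic conditions, chosen to keep C8 from epimerising.

**Step 16**
Reactants: 24 {(2E)-3-[(2R,6S,7aR)-6-[(tert-butyldimethylsilyl)oxy]-4,4,7a-trimethyl-2,4,5,6,7,7a-hexahydro-1-benzofuran-2-yl]but-2-en-1-yl}triphenylphosphonium bromide; 25 (2E,4E,6E)-2,7-dimethylocta-2,4,6-trienedial
Product: 27 (3S,5R,8R)-3-[(tert-butyldimethylsilyl)oxy]-5,8-epoxy-5,8-dihydro-12′-apo-β-caroten-12′-al, via phosphonium ylide 26 (not isolated)
Conditions: 25 (3 equiv), 1,2-epoxybutane, 65 °C; then heptane, 80 °C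
Reagents that add atoms: none
Why: Wittig olefination with the ylide released slowly by the epoxide/bromide couple and trapped at once by the excess dialdehyde (mono-olefination); the hindered Z isomer of the new disubstituted double bond should isomerise to E on heating.

**Step 17**
Reactants: 27 (3S,5R,8R)-3-[(tert-butyldimethylsilyl)oxy]-5,8-epoxy-5,8-dihydro-12′-apo-β-caroten-12′-al; 14 {(2E,4E)-5-[(1R,2R,4S)-4-[(tert-butyldimethylsilyl)oxy]-1,2-dihydroxy-2,6,6-trimethylcyclohexyl]-3-methylpenta-2,4-dien-1-yl}triphenylphosphonium bromide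
Product: 29 (3S,5R,6R,3′S,5′R,8′R)-3,3′-bis[(tert-butyldimethylsilyl)oxy]-5′,8′-epoxy-5,6,5′,8′-tetrahydro-β,β-carotene-5,6-diol, via phosphonium ylide 28 (not isolated)
Conditions: 14 (1.3 equiv), 1,2-epoxybutane, 65 °C; then heptane/EtOH, 75 °C
Reagents that add atoms: none
Why: Second Wittig olefination under the same nearly neutral conditions, which tolerate the free tertiary hydroxyls; thermal isomerisation of the hindered 11Z isomer should give the all-E polyene.

**Step 18**
Reactants: 29 (3S,5R,6R,3′S,5′R,8′R)-3,3′-bis[(tert-butyldimethylsilyl)oxy]-5′,8′-epoxy-5,6,5′,8′-tetrahydro-β,β-carotene-5,6-diol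
Product: 30 (3S,5R,6R,3′S,5′R,8′R)-5′,8′-epoxy-5,6,5′,8′-tetrahydro-β,β-carotene-3,5,6,3′-tetrol
Conditions: Bu4NF, THF, rt, dark
Reagents that add atoms: none
Why: Fluoride cleavage of both secondary silyl ethers under basic, non-acidic conditions that should leave the tertiary allylic alcohol, the furanoid C8′ centre and the polyene intact.

## Compound list

1 | 4-methylpentane-2,3-dione | CC(C)C(=O)C(C)=O | starting material
2 | 3-bromo-2-methylprop-1-ene | C=C(C)CBr | starting material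
3 | 4-methyl-3-[(2-methylprop-2-en-1-yl)oxy]pent-3-en-2-one | CC(=O)C(OCC(C)=C)=C(C)C | intermediate
4 | 4,4,6-trimethylhept-6-ene-2,3-dione (formed in situ) | CC(=O)C(=O)C(C)(C)CC(C)=C | intermediate
5 | (2R)-2-hydroxy-2,6,6-trimethyl-4-methylidenecyclohexan-1-one | O=C1C(C)(C)CC(=C)C[C@@]1(C)O | intermediate
6 | (2R)-2-hydroxy-2,6,6-trimethylcyclohexane-1,4-dione | O=C1C(C)(C)CC(=O)C[C@@]1(C)O | intermediate
7 | (2R,4S)-2,4-dihydroxy-2,6,6-trimethylcyclohexan-1-one | O=C1C(C)(C)C[C@H](O)C[C@@]1(C)O | intermediate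
8 | (2R,4S)-4-[(tert-butyldimethylsilyl)oxy]-2-hydroxy-2,6,6-trimethylcyclohexan-1-one | O=C1C(C)(C)C[C@H](O[Si](C)(C)C(C)(C)C)C[C@@]1(C)O | intermediate
9 | (2E)-3-methylpent-2-en-4-yn-1-ol | OC/C=C(C)/C#C | starting material
10 | bis(bromomagnesium) acetylide alkoxide of 9 (formed in situ) | Br[Mg]OC/C=C(C)/C#C[Mg]Br | intermediate
11 | (1S,2R,4S)-4-[(tert-butyldimethylsilyl)oxy]-1-[(3E)-5-hydroxy-3-methylpent-3-en-1-yn-1-yl]-2,6,6-trimethylcyclohexane-1,2-diol | OC/C=C(C)/C#C[C@@]1(O)C(C)(C)C[C@H](O[Si](C)(C)C(C)(C)C)C[C@@]1(C)O | intermediate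
12 | (1R,2R,4S)-4-[(tert-butyldimethylsilyl)oxy]-1-[(1E,3E)-5-hydroxy-3-methylpenta-1,3-dien-1-yl]-2,6,6-trimethylcyclohexane-1,2-diol | OC/C=C(C)/C=C/[C@@]1(O)C(C)(C)C[C@H](O[Si](C)(C)C(C)(C)C)C[C@@]1(C)O | intermediate
13 | (1R,2R,4S)-1-[(1E,3E)-5-bromo-3-methylpenta-1,3-dien-1-yl]-4-[(tert-butyldimethylsilyl)oxy]-2,6,6-trimethylcyclohexane-1,2-diol (formed in situ) | BrC/C=C(C)/C=C/[C@@]1(O)C(C)(C)C[C@H](O[Si](C)(C)C(C)(C)C)C[C@@]1(C)O | intermediate
14 | {(2E,4E)-5-[(1R,2R,4S)-4-[(tert-butyldimethylsilyl)oxy]-1,2-dihydroxy-2,6,6-trimethylcyclohexyl]-3-methylpenta-2,4-dien-1-yl}triphenylphosphonium bromide | [Br-].C(/C=C(C)/C=C/[C@@]1(O)C(C)(C)C[C@H](O[Si](C)(C)C(C)(C)C)C[C@@]1(C)O)[P+](c1ccccc1)(c1ccccc1)c1ccccc1 | intermediate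
15 | tert-butyldimethyl{[(2E)-3-methylpent-2-en-4-yn-1-yl]oxy}silane | CC(C)(C)[Si](C)(C)OC/C=C(C)/C#C | intermediate
16 | tert-butyl [(1R,5S)-5-[(tert-butyldimethylsilyl)oxy]-1,3,3-trimethyl-2-oxocyclohexyl] carbonate | O=C1C(C)(C)C[C@H](O[Si](C)(C)C(C)(C)C)C[C@@]1(C)OC(=O)OC(C)(C)C | intermediate
17 | lithium acetylide of 15 (formed in situ) | [Li]C#C/C(C)=C/CO[Si](C)(C)C(C)(C)C | intermediate
18 | lithium (1R,2R,4S)-2-[(tert-butoxycarbonyl)oxy]-4-[(tert-butyldimethylsilyl)oxy]-1-[(3E)-5-[(tert-butyldimethylsilyl)oxy]-3-methylpent-3-en-1-yn-1-yl]-2,6,6-trimethylcyclohexan-1-olate (formed in situ) | CC(C)(C)[Si](C)(C)OC/C=C(C)/C#C[C@]1([O-])C(C)(C)C[C@H](O[Si](C)(C)C(C)(C)C)C[C@@]1(C)OC(=O)OC(C)(C)C.[Li+] | intermediate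
19 | (3aR,5S,7aR)-5-[(tert-butyldimethylsilyl)oxy]-7a-[(3E)-5-[(tert-butyldimethylsilyl)oxy]-3-methylpent-3-en-1-yn-1-yl]-3a,7,7-trimethylhexahydro-2H-1,3-benzodioxol-2-one (cis-fused) | CC(C)(C)[Si](C)(C)OC/C=C(C)/C#C[C@]1(OC(=O)O2)C(C)(C)C[C@H](O[Si](C)(C)C(C)(C)C)C[C@]12C | intermediate
20 | (1R,5S)-5-[(tert-butyldimethylsilyl)oxy]-2-[(aS,3E)-5-[(tert-butyldimethylsilyl)oxy]-3-methylpenta-1,3-dien-1-ylidene]-1,3,3-trimethylcyclohexan-1-ol (allene axis S, i.e. 6S; C8–H anti to the C5 hydroxyl side) | CC(C)(C)[Si](C)(C)OC/C=C(C)/C([H])=[C@]=C1C(C)(C)C[C@H](O[Si](C)(C)C(C)(C)C)C[C@@]1(C)O | intermediate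
21 | tert-butyl{[(2E)-3-[(2R,6S,7aR)-6-[(tert-butyldimethylsilyl)oxy]-4,4,7a-trimethyl-2,4,5,6,7,7a-hexahydro-1-benzofuran-2-yl]but-2-en-1-yl]oxy}dimethylsilane | CC(C)(C)[Si](C)(C)OC/C=C(C)/[C@H]1C=C2C(C)(C)C[C@H](O[Si](C)(C)C(C)(C)C)C[C@@]2(C)O1 | intermediate
22 | (2E)-3-[(2R,6S,7aR)-6-[(tert-butyldimethylsilyl)oxy]-4,4,7a-trimethyl-2,4,5,6,7,7a-hexahydro-1-benzofuran-2-yl]but-2-en-1-ol | OC/C=C(C)/[C@H]1C=C2C(C)(C)C[C@H](O[Si](C)(C)C(C)(C)C)C[C@@]2(C)O1 | intermediate
23 | (2R,6S,7aR)-2-[(2E)-4-bromobut-2-en-2-yl]-6-[(tert-butyldimethylsilyl)oxy]-4,4,7a-trimethyl-2,4,5,6,7,7a-hexahydro-1-benzofuran (formed in situ) | BrC/C=C(C)/[C@H]1C=C2C(C)(C)C[C@H](O[Si](C)(C)C(C)(C)C)C[C@@]2(C)O1 | intermediate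
24 | {(2E)-3-[(2R,6S,7aR)-6-[(tert-butyldimethylsilyl)oxy]-4,4,7a-trimethyl-2,4,5,6,7,7a-hexahydro-1-benzofuran-2-yl]but-2-en-1-yl}triphenylphosphonium bromide | [Br-].C(/C=C(C)/[C@H]1C=C2C(C)(C)C[C@H](O[Si](C)(C)C(C)(C)C)C[C@@]2(C)O1)[P+](c1ccccc1)(c1ccccc1)c1ccccc1 | intermediate
25 | (2E,4E,6E)-2,7-dimethylocta-2,4,6-trienedial | O=C/C(C)=C/C=C/C=C(C)/C=O | starting material
26 | triphenylphosphonium ylide derived from 24 (formed in situ) | [CH-](/C=C(C)/[C@H]1C=C2C(C)(C)C[C@H](O[Si](C)(C)C(C)(C)C)C[C@@]2(C)O1)[P+](c1ccccc1)(c1ccccc1)c1ccccc1 | intermediate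
27 | (3S,5R,8R)-3-[(tert-butyldimethylsilyl)oxy]-5,8-epoxy-5,8-dihydro-12′-apo-β-caroten-12′-al (all-E C25 aldehyde) | O=C/C(C)=C/C=C/C=C(C)/C=C/C=C(C)/[C@H]1C=C2C(C)(C)C[C@H](O[Si](C)(C)C(C)(C)C)C[C@@]2(C)O1 | intermediate
28 | triphenylphosphonium ylide derived from 14 (formed in situ) | [CH-](/C=C(C)/C=C/[C@@]1(O)C(C)(C)C[C@H](O[Si](C)(C)C(C)(C)C)C[C@@]1(C)O)[P+](c1ccccc1)(c1ccccc1)c1ccccc1 | intermediate
29 | (3S,5R,6R,3′S,5′R,8′R)-3,3′-bis[(tert-butyldimethylsilyl)oxy]-5′,8′-epoxy-5,6,5′,8′-tetrahydro-β,β-carotene-5,6-diol | CC(/C=C/C=C(C)/C=C/[C@@]1(O)C(C)(C)C[C@H](O[Si](C)(C)C(C)(C)C)C[C@@]1(C)O)=C\C=C\C=C(C)\C=C\C=C(/C)[C@H]1C=C2C(C)(C)C[C@H](O[Si](C)(C)C(C)(C)C)C[C@@]2(C)O1 | intermediate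
30 | (3S,5R,6R,3′S,5′R,8′R)-5′,8′-epoxy-5,6,5′,8′-tetrahydro-β,β-carotene-3,5,6,3′-tetrol | CC(/C=C/C=C(C)/C=C/[C@@]1(O)C(C)(C)C[C@H](O)C[C@@]1(C)O)=C\C=C\C=C(C)\C=C\C=C(/C)[C@H]1C=C2C(C)(C)C[C@H](O)C[C@@]2(C)O1 | target

## Step count and risks

Total step count: 18. Longest linear sequence: 14 (steps 1–5, 10–15, 16–18).

**Step 2 (proposed new method).** The domino may stop after the Claisen stage, the hydroxy ketone product may bind copper and shut the catalyst down, or the ene closure may run with poor enantioface discrimination or with cationic proton loss that scrambles the alkene position. The fallback uses known chemistry and sets out from 3. Thermal Claisen rearrangement of the diosphenol allyl ether (xylene, 140 °C) gives diketone 4, now isolated. A Lewis-acid type 2 carbonyl-ene cyclisation (SnCl4, CH2Cl2, −78 °C) then gives racemic 2-hydroxy-2,6,6-trimethyl-4-methylidenecyclohexan-1-one F1. F1 is resolved by preparative chromatography on a chiral stationary phase, and the route is rejoined at 5.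

**Step 6.** Facial selectivity at C6 may be poor or reversed: if the magnesium alkoxide cannot reach the chelated conformer (it costs a syn-axial contact with the C3 silyloxy group), attack anti to the axial C5 oxygen would dominate and give the 6-epimer. The fallback sets out from 5, which has no C3 substituent, so that the chelated chair is accessible. Chelation-controlled addition of HC≡CMgBr gives (1S,2R)-1-ethynyl-2,6,6-trimethyl-4-methylidenecyclohexane-1,2-diol F2. Ozonolysis of the exocyclic alkene (O3, −78 °C, Me2S; the alkyne reacts far more slowly) gives (3R,4S)-4-ethynyl-3,4-dihydroxy-3,5,5-trimethylcyclohexan-1-one F3. Evans–Saksena reduction gives (1S,2R,4S)-1-ethynyl-2,6,6-trimethylcyclohexane-1,2,4-triol F4, and silylation (TBSCl, imidazole) gives (1S,2R,4S)-4-[(tert-butyldimethylsilyl)oxy]-1-ethynyl-2,6,6-trimethylcyclohexane-1,2-diol F5. Sonogashira coupling of F5 with (2E)-3-iodobut-2-en-1-ol (Pd(PPh3)2Cl2, CuI, Et3N) rejoins the route at 11.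

**Step 16.** The allyl ylide 26 may expel the C8′ alkoxide through its C9′ carbanion form (vinylogous β-elimination that opens the dihydrofuran) or epimerise C8′ before it is trapped. The fallback reverses the polarity of the last coupling and sets out from 22 and 14. Oxidation of 22 with MnO2 gives (2E)-3-[(2R,6S,7aR)-6-[(tert-butyldimethylsilyl)oxy]-4,4,7a-trimethyl-2,4,5,6,7,7a-hexahydro-1-benzofuran-2-yl]but-2-enal F6. Wittig reaction of 14 with excess 25 (1,2-epoxybutane) gives (3S,5R,6R)-3-[(tert-butyldimethylsilyl)oxy]-5,6-dihydroxy-5,6-dihydro-12′-apo-β-caroten-12′-al F7. NaBH4 reduction gives the corresponding 12′-apo-β-caroten-12′-ol F8, and CBr4/PPh3 converts it into the C25 triphenylphosphonium bromide F9. Wittig reaction of F9 with F6 (1,2-epoxybutane, then thermal isomerisation) rejoins the route at 29.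

## Further compounds

F1 | step 2 | racemic 2-hydroxy-2,6,6-trimethyl-4-methylidenecyclohexan-1-one | O=C1C(C)(C)CC(=C)CC1(C)O
F2 | step 6 | (1S,2R)-1-ethynyl-2,6,6-trimethyl-4-methylidenecyclohexane-1,2-diol | C#C[C@@]1(O)C(C)(C)CC(=C)C[C@@]1(C)O
F3 | step 6 | (3R,4S)-4-ethynyl-3,4-dihydroxy-3,5,5-trimethylcyclohexan-1-one | C#C[C@@]1(O)C(C)(C)CC(=O)C[C@@]1(C)O
F4 | step 6 | (1S,2R,4S)-1-ethynyl-2,6,6-trimethylcyclohexane-1,2,4-triol | C#C[C@@]1(O)C(C)(C)C[C@H](O)C[C@@]1(C)O
F5 | step 6 | (1S,2R,4S)-4-[(tert-butyldimethylsilyl)oxy]-1-ethynyl-2,6,6-trimethylcyclohexane-1,2-diol | C#C[C@@]1(O)C(C)(C)C[C@H](O[Si](C)(C)C(C)(C)C)C[C@@]1(C)O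
F6 | step 16 | (2E)-3-[(2R,6S,7aR)-6-[(tert-butyldimethylsilyl)oxy]-4,4,7a-trimethyl-2,4,5,6,7,7a-hexahydro-1-benzofuran-2-yl]but-2-enal | O=C/C=C(C)/[C@H]1C=C2C(C)(C)C[C@H](O[Si](C)(C)C(C)(C)C)C[C@@]2(C)O1
F7 | step 16 | (3S,5R,6R)-3-[(tert-butyldimethylsilyl)oxy]-5,6-dihydroxy-5,6-dihydro-12′-apo-β-caroten-12′-al | O=C/C(C)=C/C=C/C=C(C)/C=C/C=C(C)/C=C/[C@@]1(O)C(C)(C)C[C@H](O[Si](C)(C)C(C)(C)C)C[C@@]1(C)O
F8 | step 16 | (3S,5R,6R)-3-[(tert-butyldimethylsilyl)oxy]-5,6-dihydro-12′-apo-β-carotene-5,6,12′-triol | OC/C(C)=C/C=C/C=C(C)/C=C/C=C(C)/C=C/[C@@]1(O)C(C)(C)C[C@H](O[Si](C)(C)C(C)(C)C)C[C@@]1(C)O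
F9 | step 16 | [(3S,5R,6R)-3-[(tert-butyldimethylsilyl)oxy]-5,6-dihydroxy-5,6-dihydro-12′-apo-β-caroten-12′-yl]triphenylphosphonium bromide | [Br-].C(/C(C)=C/C=C/C=C(C)/C=C/C=C(C)/C=C/[C@@]1(O)C(C)(C)C[C@H](O[Si](C)(C)C(C)(C)C)C[C@@]1(C)O)[P+](c1ccccc1)(c1ccccc1)c1ccccc1
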